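0.170 M is the number to carry into this flask: it is the usable partner, the whole charge of coupling partner less the protic impurity, and you hold it against what the wanted excess costs.

common to all: left-handed substrate 0.10 M; right-handed substrate 0.10 M

| run | coupling partner | protic impurity | remark | time |
|---|---|---|---|---|
| Monday's | 0.10 M (fed, over 4.0 min) | 0.030 M | run made earlier |  |
| Wednesday's | 0.15 M (fed, over 4.0 min) | 0.030 M | run made earlier |  |
| flask | 0.200 M (fed, over 4.0 min) | 0.0300 M |  | 2.0 h |

| run | time / min | right-handed substrate / % | left-handed substrate / % | left-handed product / % |
|---|---|---|---|---|
| Monday's | 10.0 | 48 | 23 | 28 |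
| Monday's | 25.0 | 48 | 21 | 32 |
| Monday's | 50.0 | 46 | 18 | 31 |
| Monday's | 80.0 | 47 | 19 | 29 |
| Wednesday's | 20.0 | 45 | 5 | 46 |
| Wednesday's | 40.0 | 43 | 4 | 46 |
| Wednesday's | 50.0 | 45 | 4 | 48 |
| Wednesday's | 80.0 | 45 | 3 | 46 |

(readings scatter by 1.5 percentage points)

- whether the excess of right-handed substrate over left-handed substrate among what is left of the two reaches 90% by 2.0 h (no / yes)
- the highest excess of right-handed substrate over left-handed substrate among what is left of the two up to 2.0 h

Read the earlier runs as a ladder of time scales. The feed takes 4.0 min. On the next rung, Monday's run reads 23% left-handed substrate at 10.0 min and still 19% at 80.0 min, so its main change is over early, and the 2.0 h allowed for this flask is far longer. Monday's run lost 0.0680 M of substrate against a usable 0.0700 M, which supports the subtraction as a ceiling. Wednesday's run lost 0.104 M against 0.120 M, so these readings leave a gap of 0.0160 M.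

Compare the two hands at one moment. Wednesday's run at 50.0 min gives a reading of the selectivity factor, the ratio of the logarithms of what is left of each hand, of 24.0, and that lead drifts away as the left-handed substrate thins. By my reckoning with this reading, 90% excess costs 0.107 M of partner, so this flask should keep a margin of 0.0630 M, larger than the gap in Wednesday's run.

The forecast, with a selectivity of about 20 against my 24.0, and reckoning “With 0.17 M usable”, says yes, with a top of 99.4%, between 98% and 99.9%.

The flask gives yes, with a top of 99.5%.

    coupling partner + left-handed substrate → left-handed product (k = 0.0550 /M/s)
    coupling partner + protic impurity → quenched reagent (k = 0.0980 /M/s)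
    coupling partner → decomposition product (k = 1.50 × 10⁻⁵ /s)
    coupling partner + right-handed substrate → right-handed product (k = 0.00200 /M/s)
    coupling partner → decomposed reagent (k = 4.10 × 10⁻⁴ /s)

The flask reaches 90% at 0.248 h, with right-handed substrate left at 44.7% of the two substrates charged together. At 2.00 h in this flask, beside the 0.0300 M of quenched reagent, the two products hold 0.120 M of partner, and with decomposed reagent, decomposition product and remaining partner the count comes to 0.170 M, the usable 0.170 M. Monday's run had a usable 0.0700 M, below the 0.107 M that the excess costs, and at 50.0 min its readings give an excess of 43.8%.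

All runs stem from a simulated flask for an exercise; scatter was added.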